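**Strategy.** Everything rests on disconnecting the quinone ring (ring B) at the bond between carbonyl carbon C1 and the side-chain-bearing carbon C2. A thermal Moore rearrangement forms this bond: a 2-alkynyl-2-hydroxybenzocyclobutenone opens to an o-quinoid ketene, whose ketene carbon closes onto the distal alkyne carbon; the four-membered ring thus expands to the 1,4-naphthoquinone in one operation, and the hydroxyl hydrogen ends up at C3. The step exploits the symmetric 5,8-dioxygenated ring A (a symmetric benzocyclobutenedione accepts the acetylide at either carbonyl) and the C2 position of the (S)-carbinol side chain, which enters as an enantioenriched propargylic alcohol. Ring A carries MOM ethers until the last step.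

Key step: step 8

Remark: the target is read as the (S)-configured (alkannin-series) ester of tiglic acid ((E)-2-methylbut-2-enoic acid); naphthazarins equilibrate between tautomers, and the route delivers the tautomer drawn, with the side chain on the quinone ring.

**Step 1**
Reactants: 1 2-chlorobenzene-1,4-diol (chlorohydroquinone)
Product: 2 2-chloro-1,4-bis(methoxymethoxy)benzene
Conditions: MOMCl, i-Pr2NEt, CH2Cl2, 0 → 25 °C
Reagents that add atoms: chloromethyl methyl ether (MOMCl), COCCl
Why: O-alkylation of both phenols with the reactive α-chloro ether (Williamson-type etherification) should give the bis(MOM) ether, which directs the lithiation of step 2 and is removable by mild acid at the end.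

**Step 2**
Reactants: 2 2-chloro-1,4-bis(methoxymethoxy)benzene; 3 tris(trimethylsiloxy)ethylene
Product: 7 2-hydroxy-3,6-bis(methoxymethoxy)benzocyclobuten-1(2H)-one (racemic α-ketol), via aryllithium 4 (not isolated), via aryne 5 (not isolated), via silylated cycloadduct 6 (not isolated)
Conditions: s-BuLi, THF, −78 °C; then 3 (3 equiv), −78 → 0 °C; then AcOH/H2O/THF, 25 °C
Reagents that add atoms: none
Why: Directed ortho-lithiation at the position flanked by Cl and OMOM and loss of LiCl on warming should give the symmetric aryne 5, which is trapped in the [2+2] cycloaddition of arynes with ketene silyl acetals (no regiochemical question, since 5 is symmetric), and mild acid hydrolysis of the three silyl ethers unveils the α-ketol.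

**Step 3**
Reactants: 7 2-hydroxy-3,6-bis(methoxymethoxy)benzocyclobuten-1(2H)-one
Product: 8 3,6-bis(methoxymethoxy)benzocyclobutene-1,2-dione
Conditions: Dess–Martin periodinane, CH2Cl2, 0 → 25 °C
Reagents that add atoms: none
Why: Dess–Martin oxidation of the benzylic α-hydroxy ketone to the 1,2-dione runs under near-neutral conditions that should leave the MOM ethers and the strained ring intact.

**Step 4**
Reactants: 9 4-methylpent-3-enoic acid
Product: 11 N-methoxy-N,4-dimethylpent-3-enamide, via acyl imidazole 10 (not isolated)
Conditions: CDI, CH2Cl2, 25 °C; then MeNH(OMe)·HCl, 25 °C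
Reagents that add atoms: N,O-dimethylhydroxylamine hydrochloride, CNOC.Cl
Why: Activation as the acyl imidazole and aminolysis (Weinreb amide formation) needs no strong base, so the β,γ-double bond should not move into conjugation.

**Step 5**
Reactants: 11 N-methoxy-N,4-dimethylpent-3-enamide; 12 ethynylmagnesium bromide
Product: 14 6-methylhept-5-en-1-yn-3-one, via magnesium chelate 13 (not isolated)
Conditions: THF, 0 °C; inverse quench into cold 1 M aq. HCl/Et2O
Reagents that add atoms: none
Why: Weinreb ketone synthesis: the stable magnesium chelate 13 stops the addition at the ketone stage, and the cold acidic quench keeps the liberated amine protonated so that it cannot add to the ynone.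

**Step 6**
Reactants: 14 6-methylhept-5-en-1-yn-3-one
Product: 16 (3S)-6-methylhept-5-en-1-yn-3-ol, via borinate 15 (not isolated)
Conditions: (S)-Alpine-Borane (B-isopinocampheyl-9-borabicyclo[3.3.1]nonane from (−)-α-pinene), THF, 0 → 25 °C; then MeCHO; then HOCH2CH2NH2, Et2O, 0 °C
Reagents that add atoms: none
Why: Midland reduction: hydride passes from the isopinocampheyl C–H to the ketone through a six-membered boat-like transition state in which the slim ethynyl group lies next to the pinane methyl, so the reagent from (−)-α-pinene should set the (S)-carbinol center, under neutral conditions that leave the β,γ-alkene in place.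

**Step 7**
Reactants: 16 (3S)-6-methylhept-5-en-1-yn-3-ol; 8 3,6-bis(methoxymethoxy)benzocyclobutene-1,2-dione
Product: 18 2-hydroxy-2-[(3S)-3-hydroxy-6-methylhept-5-en-1-yn-1-yl]-3,6-bis(methoxymethoxy)benzocyclobuten-1(2H)-one (both epimers at C2), via dilithio alkynolate 17 (not isolated)
Conditions: 16, n-BuLi (2 equiv), THF, −78 → −20 °C; then 8, THF, −78 °C; AcOH quench at −78 °C
Reagents that add atoms: none
Why: 1,2-Addition of the acetylide end of dianion 17 to one carbonyl of the strained, symmetric 1,2-dione (either carbonyl gives the same adduct, and the lithium alkoxide formed shields the second carbonyl); the new carbinol center forms as a mixture of epimers that is erased in step 8, and the (S)-center is not touched.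

**Step 8**
Reactants: 18 2-hydroxy-2-[(3S)-3-hydroxy-6-methylhept-5-en-1-yn-1-yl]-3,6-bis(methoxymethoxy)benzocyclobuten-1(2H)-one
Product: 21 2-[(1S)-1-hydroxy-4-methylpent-3-en-1-yl]-5,8-bis(methoxymethoxy)naphthalene-1,4-dione, via o-quinoid ketene 19 (not isolated), via aromatic diradical 20 (not isolated)
Conditions: degassed p-xylene (0.01 M), 138 °C
Reagents that add atoms: none
Why: Thermal 4π-electrocyclic opening of the benzocyclobutenone breaks the C1–C2 bond of the four-membered ring with outward rotation of the hydroxyl group, which gives the o-quinoid ketene 19 with the alkynyl group held next to the ketene. The ketene carbon then bonds to the distal alkyne carbon to give the aromatic diradical 20 (phenoxyl radical at O1, sigma radical at C3), and transfer of the hydroxyl hydrogen to C3 gives the quinone; this is the Moore rearrangement of 4-alkynyl-4-hydroxycyclobutenones, applied here to a benzocyclobutenedione adduct. The six-membered quinone ring is closed in the 6-endo-dig mode, and no other ring is formed. No stereocenter is created: the carbinol center of the four-membered ring is destroyed, and the (S)-center of the side chain is retained because no bond to it is made or broken under these neutral conditions. The selectivity needed is 6-endo closure over 5-exo closure to a 2-alkylidene-indane-1,3-dione, and it is secured by the alkyl-type substituent at the alkyne terminus, which gives no stabilisation to the exocyclic vinyl radical of the 5-exo path. High dilution and degassed solvent should keep the short-lived diradical from intermolecular reactions.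

**Step 9**
Reactants: 21 2-[(1S)-1-hydroxy-4-methylpent-3-en-1-yl]-5,8-bis(methoxymethoxy)naphthalene-1,4-dione; 22 tiglic acid ((2E)-2-methylbut-2-enoic acid)
Product: 23 (1S)-1-[5,8-bis(methoxymethoxy)-1,4-dioxo-1,4-dihydronaphthalen-2-yl]-4-methylpent-3-en-1-yl (2E)-2-methylbut-2-enoate
Conditions: DCC, DMAP (cat.), CH2Cl2, 0 → 25 °C
Reagents that add atoms: none
Why: Steglich esterification acylates the secondary alcohol at oxygen, so the C–O bond of the stereocenter is not broken (retention), and the more stable (E)-geometry of the tiglate should be kept.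

**Step 10**
Reactants: 23 (1S)-1-[5,8-bis(methoxymethoxy)-1,4-dioxo-1,4-dihydronaphthalen-2-yl]-4-methylpent-3-en-1-yl (2E)-2-methylbut-2-enoate
Product: 24 (1S)-1-(5,8-dihydroxy-1,4-dioxo-1,4-dihydronaphthalen-2-yl)-4-methylpent-3-en-1-yl (2E)-2-methylbut-2-enoate (target)
Conditions: 3 M aq. HCl, THF, 25 °C
Reagents that add atoms: none
Why: Acid-catalysed acetal hydrolysis of the two aryl MOM ethers, helped by the peri carbonyl groups that end up hydrogen-bonded to the freed phenols, should release the naphthazarin; the ester, the trisubstituted alkene and the stereocenter (next to the electron-poor quinone, hence not ionisable) should survive dilute acid at room temperature.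

**Compound list**
1 | 2-chlorobenzene-1,4-diol (chlorohydroquinone) | Oc1ccc(O)c(Cl)c1 | starting material
2 | 2-chloro-1,4-bis(methoxymethoxy)benzene | COCOc1ccc(OCOC)c(Cl)c1 | intermediate
3 | tris(trimethylsiloxy)ethylene | C[Si](C)(C)OC=C(O[Si](C)(C)C)O[Si](C)(C)C | starting material
4 | 2-chloro-3-lithio-1,4-bis(methoxymethoxy)benzene (not isolated) | [Li]c1c(Cl)c(OCOC)ccc1OCOC | intermediate
5 | 3,6-bis(methoxymethoxy)benzyne (not isolated) | COCOC1=CC=C(OCOC)C#C1 | intermediate
6 | 3,6-bis(methoxymethoxy)-1,1,2-tris(trimethylsiloxy)benzocyclobutene, racemic (not isolated) | COCOc1ccc(OCOC)c2c1C(O[Si](C)(C)C)C2(O[Si](C)(C)C)O[Si](C)(C)C | intermediate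
7 | 2-hydroxy-3,6-bis(methoxymethoxy)benzocyclobuten-1(2H)-one, racemic | COCOc1ccc(OCOC)c2c1C(O)C2=O | intermediate
8 | 3,6-bis(methoxymethoxy)benzocyclobutene-1,2-dione | COCOc1ccc(OCOC)c2c1C(=O)C2=O | intermediate
9 | 4-methylpent-3-enoic acid | CC(C)=CCC(=O)O | starting material
10 | 1-(4-methylpent-3-enoyl)imidazole (not isolated) | CC(C)=CCC(=O)n1ccnc1 | intermediate
11 | N-methoxy-N,4-dimethylpent-3-enamide | CC(C)=CCC(=O)N(C)OC | intermediate
12 | ethynylmagnesium bromide | C#C[Mg]Br | starting material
13 | bromomagnesium salt of the tetrahedral adduct of 11 and 12 (not isolated) | CC(C)=CCC(C#C)(O[Mg]Br)N(C)OC | intermediate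
14 | 6-methylhept-5-en-1-yn-3-one | CC(C)=CCC(=O)C#C | intermediate
15 | B-[(3S)-6-methylhept-5-en-1-yn-3-yloxy]-9-borabicyclo[3.3.1]nonane (not isolated) | CC(C)=CC[C@H](OB1C2CCCC1CCC2)C#C | intermediate
16 | (3S)-6-methylhept-5-en-1-yn-3-ol | CC(C)=CC[C@H](O)C#C | intermediate
17 | lithium (3S)-1-lithio-6-methylhept-5-en-1-yn-3-olate (not isolated) | CC(C)=CC[C@H](O[Li])C#C[Li] | intermediate
18 | 2-hydroxy-2-[(3S)-3-hydroxy-6-methylhept-5-en-1-yn-1-yl]-3,6-bis(methoxymethoxy)benzocyclobuten-1(2H)-one, both epimers at C2 | COCOc1ccc(OCOC)c2c1C(=O)C2(O)C#C[C@@H](O)CC=C(C)C | intermediate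
19 | ring-opened o-quinoid ketene: 1,4-bis(methoxymethoxy)cyclohexa-1,3-diene with an oxomethylidene group at C5 and a (4S)-1,4-dihydroxy-7-methyloct-6-en-2-yn-1-ylidene group at C6, alkynyl cis to the ketene (not isolated) | COCOC1=CC=C(OCOC)C(=C=O)/C1=C(/O)C#C[C@@H](O)CC=C(C)C | intermediate
20 | 4-hydroxy-2-[(1S)-1-hydroxy-4-methylpent-3-en-1-yl]-5,8-bis(methoxymethoxy)naphthalene diradical, oxyl at O1 and sigma radical at C3 (not isolated) | [O]c1c([C@@H](O)CC=C(C)C)[c]c(O)c2c(OCOC)ccc(OCOC)c12 | intermediate
21 | 2-[(1S)-1-hydroxy-4-methylpent-3-en-1-yl]-5,8-bis(methoxymethoxy)naphthalene-1,4-dione | COCOc1ccc(OCOC)c2c1C(=O)C=C([C@@H](O)CC=C(C)C)C2=O | intermediate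
22 | tiglic acid, (2E)-2-methylbut-2-enoic acid | C/C=C(\C)C(=O)O | starting material
23 | (1S)-1-[5,8-bis(methoxymethoxy)-1,4-dioxo-1,4-dihydronaphthalen-2-yl]-4-methylpent-3-en-1-yl (2E)-2-methylbut-2-enoate | C/C=C(\C)C(=O)O[C@@H](CC=C(C)C)C1=CC(=O)c2c(OCOC)ccc(OCOC)c2C1=O | intermediate
24 | (1S)-1-(5,8-dihydroxy-1,4-dioxo-1,4-dihydronaphthalen-2-yl)-4-methylpent-3-en-1-yl (2E)-2-methylbut-2-enoate | C/C=C(\C)C(=O)O[C@@H](CC=C(C)C)C1=CC(=O)c2c(O)ccc(O)c2C1=O | target

**Step count.** Total: 10 steps. Longest linear sequence: 7 steps (steps 1, 2, 3, 7, 8, 9, 10; the alkyne branch, steps 4, 5, 6, then 7 to 10, is equally long).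

**Steps most likely to fail**

Step 8 (key step). The ring closure may take the 5-exo course to a 2-alkylidene-indane-1,3-dione, or the sigma radical at C3 of 20 may add to the side-chain alkene before it receives the hydroxyl hydrogen. Fallback: set out from dione 8 and alkynol 16 and avoid radical intermediates by a metal-mediated route. Insertion of ClCo(PPh3)3 (monovalent cobalt) into the C1–C2 bond of 8 in benzene should give chloro[3,6-bis(methoxymethoxy)phthaloyl]bis(triphenylphosphine)cobalt F1 (trivalent cobalt). Chloride abstraction with AgBF4 in MeCN and heating with 16 should insert the alkyne between the two acyl–cobalt bonds and release quinone 21 by reductive elimination, where the route is rejoined. The symmetry of F1 again removes any regiochemical question.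

Step 2. Silyl transfer from 3 to aryllithium 4, or addition of 4 to aryne 5, may outrun the cycloaddition. Fallback: set out from 1 and build the dione in the methyl ether series by the classical sequence. O-Methylation (MeI, K2CO3, acetone) should give 2-chloro-1,4-dimethoxybenzene F2. NaNH2 in THF at reflux with 1,1-dimethoxyethylene should lead, by way of 3,6-dimethoxybenzyne F3, to the ketal 1,1,3,6-tetramethoxybenzocyclobutene F4. Aqueous HCl should give 3,6-dimethoxybenzocyclobuten-1(2H)-one F5. Radical bromination (NBS, dibenzoyl peroxide, CCl4, reflux) should give 2,2-dibromo-3,6-dimethoxybenzocyclobuten-1(2H)-one F6, and hydrolysis in aqueous H2SO4 should give 3,6-dimethoxybenzocyclobutene-1,2-dione F7. BBr3 in CH2Cl2 should give 3,6-dihydroxybenzocyclobutene-1,2-dione F8, and MOMCl with i-Pr2NEt then gives 8, where the route is rejoined.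

Step 10. Under aqueous acid the trisubstituted alkene may add water or HCl, or the ester may be lost, before the second MOM ether is cleaved. Fallback: set out from 21, change the order of the last two operations and use an aprotic cleavage. B-Bromocatecholborane in CH2Cl2 at −78 °C, then aqueous work-up, should give alkannin, 5,8-dihydroxy-2-[(1S)-1-hydroxy-4-methylpent-3-en-1-yl]naphthalene-1,4-dione F9. Only the side-chain hydroxyl of F9 should then be esterified with 22 (DCC, DMAP cat., CH2Cl2), because both phenols are held in hydrogen bonds to the quinone carbonyls, and this gives target 24 directly.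

**Further compounds**
F1 | step 8 | chloro[3,6-bis(methoxymethoxy)phthaloyl]bis(triphenylphosphine)cobalt | COCOc1ccc(OCOC)c2c1C(=O)[Co-2](Cl)([P+](c1ccccc1)(c1ccccc1)c1ccccc1)([P+](c1ccccc1)(c1ccccc1)c1ccccc1)C2=O
F2 | step 2 | 2-chloro-1,4-dimethoxybenzene | COc1ccc(OC)c(Cl)c1
F3 | step 2 | 3,6-dimethoxybenzyne | COC1=CC=C(OC)C#C1
F4 | step 2 | 1,1,3,6-tetramethoxybenzocyclobutene | COc1ccc(OC)c2c1CC2(OC)OC
F5 | step 2 | 3,6-dimethoxybenzocyclobuten-1(2H)-one | COc1ccc(OC)c2c1CC2=O
F6 | step 2 | 2,2-dibromo-3,6-dimethoxybenzocyclobuten-1(2H)-one | COc1ccc(OC)c2c1C(=O)C2(Br)Br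
F7 | step 2 | 3,6-dimethoxybenzocyclobutene-1,2-dione | COc1ccc(OC)c2c1C(=O)C2=O
F8 | step 2 | 3,6-dihydroxybenzocyclobutene-1,2-dione | Oc1ccc(O)c2c1C(=O)C2=O
F9 | step 10 | alkannin, 5,8-dihydroxy-2-[(1S)-1-hydroxy-4-methylpent-3-en-1-yl]naphthalene-1,4-dione | CC(C)=CC[C@H](O)C1=CC(=O)c2c(O)ccc(O)c2C1=O
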